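## Retrosynthetic overview
1. Both C(sp)–thienyl bonds are cut last by a double desilylative Sonogashira coupling. All four thiophene rings are bought ready-made as 5-bromo-2,2'-bithiophene.
2. The remaining cis-1,2-diethynylcyclobutane is kept masked as a bicycle in which a Me2Si–O–SiMe2 strap joins the two alkyne termini.
3. Key disconnection: retro-[2+2] across both cyclobutane bonds (CH–CH and CH2–CH2) gives an acyclic bis(but-3-en-1-ynyl)disiloxane.
4. The bis-enyne comes from 1,4-dichlorobut-2-ene (as a vinylacetylide source) and 1,3-dichlorotetramethyldisiloxane.
5. Ring order: the cyclobutane and the nine-membered disiloxane ring form together in step 2. The strap ring is opened again in step 3.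

Assumption: the two substituents are identical and the descriptors are (1R,2S), so the SMILES encodes the cis, meso (achiral) isomer. There is no enantiomer to select, and the stereochemical task is exclusive cis relative configuration.

## Route

**Step 1**
Reactants: 1 (E)-1,4-dichlorobut-2-ene (2.1 equiv); 2 1,3-dichloro-1,1,3,3-tetramethyldisiloxane (1 equiv)
Product: 4 1,3-di(but-3-en-1-yn-1-yl)-1,1,3,3-tetramethyldisiloxane, via lithium but-3-en-1-ynide 3 (not isolated)
Conditions: LDA (commercial solution, 3.0 equiv per 1), THF, −78 → 0 °C; then 2, −78 °C → rt; pH 7 work-up, short-path distillation (BHT, <60 °C)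
Reagents that add atoms: none
Why: Three equivalents of LDA per molecule of 1 remove two HCl (base-induced double dehydrohalogenation) and the acetylenic proton to give 3, which displaces both Si–Cl bonds of 2 (nucleophilic substitution at silicon, standard alkyne C-silylation); no stereocentre is formed.

**Step 2**
Reactants: 4 1,3-di(but-3-en-1-yn-1-yl)-1,1,3,3-tetramethyldisiloxane
Product: 6 (1R,9S)-4,4,6,6-tetramethyl-5-oxa-4,6-disilabicyclo[7.2.0]undeca-2,7-diyne (cis-fused; meso), via eleven-membered bis-propargylic 1,4-diradical 5 (not isolated)
Conditions: xanthone (20 mol %), degassed MeCN (3 mM), 365 nm LED, 10 °C (batch or FEP-tube flow); neutral silica plug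
Reagents that add atoms: none
Why: Proposed new method: triplet energy transfer from xanthone (ET about 74 kcal/mol) populates the enyne T1 state, whose terminal CH2 adds to the facing terminal CH2 of the second arm (the two rigid C≡C rods can lie parallel, in register and about 3.2 Å apart, because only the two nearly barrierless Si–O torsions are free) to give the doubly propargyl-stabilised diradical 5, which after intersystem crossing either reverts to 4 or closes to the head-to-head cyclobutane, and only cis closure is possible because a trans fusion would place the Si atoms about 8 Å apart against about 3.2 Å allowed by Si–O–Si, so the cyclobutane and the nine-membered ring (alkyne angles estimated at 170–172°) form together with both stereocentres set cis by the strap, while 6 has lost the enyne chromophore and is not re-excited; the closest known reaction types are the temporary-silicon-tethered intramolecular [2+2] photocycloaddition and the triplet-sensitised [2+2] cycloaddition of 1,3-dienes and 1,3-enynes.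

**Step 3**
Reactants: 6 (1R,9S)-4,4,6,6-tetramethyl-5-oxa-4,6-disilabicyclo[7.2.0]undeca-2,7-diyne; 7 5-bromo-2,2'-bithiophene (2.2 equiv)
Product: 9 isocardopatine = (1R,2S)-1,2-bis[(2,2'-bithiophen-5-yl)ethynyl]cyclobutane (cis; meso), via cis-1,2-diethynylcyclobutane 8 (not isolated)
Conditions: Pd(PPh3)4 (5 mol %), CuI (10 mol %), i-Pr2NH/THF, TBAF (1 M in THF, 2.2 equiv, slow addition), Ar, dark, rt → 45 °C
Reagents that add atoms: none
Why: Fluoride cleaves both C(sp)–Si bonds (protodesilylation) and the volatile diyne 8 is consumed at once in a double Sonogashira coupling with the reactive 2-bromothiophene terminus of 7, under conditions too weakly basic and too cool to epimerise the propargylic stereocentres or trigger the Cope rearrangement of a cis-dialkynylcyclobutane, so the cis configuration from step 2 is carried through unchanged.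

## Compound list
1 | (E)-1,4-dichlorobut-2-ene | ClC/C=C/CCl | starting material
2 | 1,3-dichloro-1,1,3,3-tetramethyldisiloxane | C[Si](C)(Cl)O[Si](C)(C)Cl | starting material
3 | lithium but-3-en-1-ynide | [Li]C#CC=C | intermediate
4 | 1,3-di(but-3-en-1-yn-1-yl)-1,1,3,3-tetramethyldisiloxane | C=CC#C[Si](C)(C)O[Si](C)(C)C#CC=C | intermediate
5 | 2,2,11,11-tetramethyl-1-oxa-2,11-disilacycloundeca-3,9-diyne-5,8-diyl (1,4-diradical) | C[Si]1(C)O[Si](C)(C)C#C[CH]CC[CH]C#C1 | intermediate
6 | (1R,9S)-4,4,6,6-tetramethyl-5-oxa-4,6-disilabicyclo[7.2.0]undeca-2,7-diyne (cis, meso) | C[Si]1(C)O[Si](C)(C)C#C[C@@H]2CC[C@@H]2C#C1 | intermediate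
7 | 5-bromo-2,2'-bithiophene | Brc1ccc(-c2cccs2)s1 | starting material
8 | (1R,2S)-1,2-diethynylcyclobutane (cis, meso) | C#C[C@@H]1CC[C@@H]1C#C | intermediate
9 | isocardopatine, (1R,2S)-1,2-bis[(2,2'-bithiophen-5-yl)ethynyl]cyclobutane (cis, meso) | C(#C[C@@H]1CC[C@@H]1C#Cc1ccc(-c2cccs2)s1)c1ccc(-c2cccs2)s1 | target

## Step count and risks
Total step count: 3. Longest linear sequence: 3.

**Most likely to fail, first: step 2.** The enyne triplet may decay by C=C twisting, diradical 5 may only revert to 4, the strain of the nine-membered diyne may block closure, or oligomers may form.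
The fallback sets out from 4 (together with 7) and comes back at 9. It gives up the strap and dimerises the full chromophore.
- 4 is put through the Pd(PPh3)4/CuI/TBAF coupling with 7. This frees but-1-en-3-yne F2 in the flask and couples it to 5-(but-3-en-1-yn-1-yl)-2,2'-bithiophene F3.
- F3 has a long-lived triplet that is reached by direct excitation. It is irradiated at 365 nm in concentrated, degassed benzene (at least 0.5 M).
- It dimerises head-to-head through the bis-propargylic diradical to give 9 and its racemic trans isomer cardopatine F4.
- The two isomers are separated by chromatography or preparative HPLC.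

**Second: step 1.** Elimination may be incomplete, the allylic chloride may be aminated, the vinylacetylide may polymerise, or an aminosilane may form.
The fallback sets out from 2 and comes back at 4. It makes the C(sp)–C(sp2) bond last instead of the Si–C(sp) bond.
- 2 is treated with ethynylmagnesium bromide (THF, 0 °C) to give 1,3-diethynyl-1,1,3,3-tetramethyldisiloxane F1.
- Both vinyl groups are then attached by a double Sonogashira coupling with vinyl bromide (Pd(PPh3)4, CuI, Et3N, THF, sealed vessel, rt).
- No metal vinylacetylide is generated at any point.

**Third: step 3.** Volatile 8 may be lost, Glaser oligomers may form, or coupling may stop at the mono-adduct.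
The fallback sets out from 6 and comes back at 9. It reverses the polarity of the coupling.
- 6 is bromodesilylated with NBS/AgF (MeCN, rt, dark) to give (1R,2S)-1,2-bis(bromoethynyl)cyclobutane F5. This compound is non-volatile and cannot homocouple oxidatively.
- F5 then acts as the electrophile in a double Suzuki–Miyaura coupling with commercial 2,2'-bithiophene-5-boronic acid pinacol ester (CC1(C)OB(OC1(C)C)c1ccc(-c2cccs2)s1).
- Coupling conditions are Pd(dppf)Cl2, K3PO4, THF/H2O, 40 °C.

## Further compounds
F1 | step 1 | 1,3-diethynyl-1,1,3,3-tetramethyldisiloxane | C#C[Si](C)(C)O[Si](C)(C)C#C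
F2 | step 2 | but-1-en-3-yne | C=CC#C
F3 | step 2 | 5-(but-3-en-1-yn-1-yl)-2,2'-bithiophene | C=CC#Cc1ccc(-c2cccs2)s1
F4 | step 2 | cardopatine, racemic trans-1,2-bis[(2,2'-bithiophen-5-yl)ethynyl]cyclobutane (1R,2R enantiomer drawn) | C(#C[C@@H]1CC[C@H]1C#Cc1ccc(-c2cccs2)s1)c1ccc(-c2cccs2)s1
F5 | step 3 | (1R,2S)-1,2-bis(bromoethynyl)cyclobutane (cis, meso) | BrC#C[C@@H]1CC[C@@H]1C#CBr
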